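## Analysis of the target

The target is a flavan-3-ol: ring A (a phloroglucinol-type benzene) is fused to the dihydropyran ring C, which carries the catechol ring B at C2. The two adjacent stereocentres, C2 (R, aryl) and C3 (R, acyloxy), are cis on ring C. This is the epicatechin arrangement, the less stable one under equilibrating conditions. O3 (secondary, axial) and the phenolic O5 carry galloyl esters. O7, the two ring B hydroxyls and the six gallate hydroxyls are free, nine phenols in all. The compound is therefore sensitive to air and base (catechol and pyrogallol units, a labile aryl ester at O5), and C2 can epimerise through heterolysis of the C2–O1 bond. The real difficulty is to tell O5 from O7, two phenols in almost identical surroundings on ring A, while holding the 2,3-cis relationship and the absolute configuration. The strategy rests on the 1,3,5-oxygenation of ring A: C5, C7 and C8a bear oxygen and alternate with C4a, C6 and C8, so ring A can be cut into three ynol ether units, C4a≡C5, C6≡C7 and C8≡C8a. O5, O7 and O1 then belong to three different alkynes and are distinct from the start, and two of the alkynes are joined through C4–C3–C2–O1, the chain that holds both stereocentres.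

## Retrosynthetic reasoning

**24 ⇐ 23.** The nine benzyl C–O bonds are cut last. Hydrogenolysis is the one deprotection that leaves both esters alone, above all the aryl ester at O5, and the air-sensitive polyphenol appears only in the final step.

**23 ⇐ 21 + 22.** Both ester bonds (O3–CO and O5–CO) are cut together, giving diol 21 and two molecules of acid 22. The same acyl group goes onto both oxygens, so O3 and O5 need only be distinguished from O7 and the ring B oxygens, which stay benzylated.

**21 ⇐ 20.** O3 and O5 carry acid-labile groups in 20 (methoxymethyl on O3, tert-butyl on O5). One acid treatment removes both while the benzyl ethers survive, so a single step frees exactly the two hydroxyls that are to be acylated.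

**20 ⇐ 15 + 19 (key disconnection).** Three bonds of ring A are cut: C4a–C8a, C5–C6 and C7–C8. This is the only Kekulé dissection that keeps every triple bond outside ring C; the other would place C4a≡C8a inside the six-membered ring. It gives diyne 15, in which the ynol ethers C4a≡C5 and C8≡C8a are tethered through C4–C3–C2–O1, and benzyl ethynyl ether 19, which supplies C6, C7 and O7. The gain is that both rings close in one step, the three ring A oxygens arrive already differentiated (tert-butyl, benzyl, ring oxygen), and no bond to C2 or C3 is touched. The forward reaction, a rhodium-catalysed [2+2+2] cycloaddition, must join three electron-rich alkynes in the cross sense and orient 19 so that its oxygen ends on C7.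

**15 ⇐ 13 ⇐ 8 + 10.** The terminal ethynyl ether on O1 is the most fragile group, so it is unveiled last from the robust (E)-1,2-dichlorovinyl ether 13 by base. The C4–C4a bond is cut next: the C5 ynol ether is introduced as a carbon nucleophile, acetylide 12 from 10, which displaces the triflate 11 of alcohol 8.

- A silyl ynol ether on C5 was considered and set aside. It would have to be made by oxygenating a terminal acetylide and silylating the ynolate. Neither operation can be run beside the acidic C–H of the second ynol ether, nor before the organolithium step that unveils it, because alkyllithiums cleave the Si–O bond of silyl ynol ethers.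
- The tert-butyl ynol ether needs no oxidation step, is inert to the base used later, is bulky at C5, and comes off together with the O3 acetal.

**8 ⇐ 6 ⇐ 4 + 5.** C4 is taken back from the primary alcohol to a vinyl group (oxidative cleavage, then reduction), and the O1–C8a bond to the alkoxide of 4 and trichloroethylene 5. The dichlorovinyl group is installed first because 4 has only one free hydroxyl, so no protecting group is needed for O1.

**4 ⇐ 1 + 2.** The C2–C3 bond is cut between aldehyde 1 and the oxygen-bearing carbon of allyl ether 2. The forward reaction is an alkoxyallylboration through borane 3. It sets C2 and C3 together, syn and in the required absolute sense, with O3 already a methoxymethyl ether and O1 a free hydroxyl. Cutting here uses a purchasable ring B aldehyde and avoids any later differentiation of a diol.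

**19 ⇐ 16 + 5; 10 ⇐ 9 + 5.** Both remaining ynol ethers come from an alcohol (16 or 9) and trichloroethylene 5 by the same addition and elimination sequence. All six carbons of ring A thus come from three molecules of 5.

## Alternatives that were turned down

**Alternative 1:** Aryne–enal cascade.
- Disconnection: O1–C8a and C4–C4a by addition of an aldehyde across a ring A aryne, then O1–C2 by electrocyclisation.
- Forward key step: fluoride frees the aryne from an ortho-silyl aryl triflate; the carbonyl oxygen of a Z-configured 2-alkoxy-3-arylpropenal adds at C8a and its carbon at C4a; the benzoxete opens to an ortho-quinone methide; oxa-6π closure gives racemic 7-(benzyloxy)-2-[3,4-bis(benzyloxy)phenyl]-3,5-bis(methoxymethoxy)-2H-chromene A1.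
- For: the route is convergent, O5 and O7 differ before the key step, and the C5 alkoxy group directs the attack on the aryne. Aryne–enal annulation to 2H-chromenes is an established reaction type, so on precedent this alternative is stronger than the chosen key step.
- Against: A1 is racemic and still an enol ether across C3=C4. C2 arises in a thermal pericyclic step with no handle for asymmetric induction, and a 2H-chromene can racemise by reversible ring opening. Absolute configuration and the cis relationship would both depend on a later enantio- and diastereoselective reduction of a racemic enol ether in the presence of benzyl ethers, or on a resolution. The differentiated aryne precursor also costs several steps.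
- Comparison: the chosen strategy fixes C2 and C3 by a reagent-controlled allylboration before any ring is made, and its key step cannot disturb them. It pays for this with a cyclotrimerisation that has no direct precedent.

**Alternative 2:** Carbenoid C–H insertion to a temporary dihydrobenzofuran.
- Disconnection: C2–C3.
- Forward key step: Rh2(PTTL)4 (enantiomer chosen for the configuration of A2), dirhodium tetrakis(N-phthaloyl-tert-leucinate), decomposes an aryldiazoacetate on ring A. The carbenoid carbon (future C3) inserts into the benzylic C–H bond of the ring B benzyl ether on O1 and gives methyl cis-6-(benzyloxy)-2-[3,4-bis(benzyloxy)phenyl]-4-(triisopropylsilyloxy)-2,3-dihydrobenzofuran-3-carboxylate A2, whose ester carbon is the future C4.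
- For: enantioselective, cis-selective C–H insertion to 2-aryl-dihydrobenzofurans is known chemistry, again stronger on precedent than the chosen key step. O5 (silyl) and O7 (benzyl) are differentiated.
- Against: A2 has the wrong ring size, and C3 carries carbon instead of oxygen. C4 must be inserted between C3 and C4a and oxygen brought to C3, which means a 1,2-aryl shift through a cationic C3. That erases the stereocentre the catalyst set and reopens the cis/trans question at the capture step, where the trans arrangement is expected to be favoured. Several operations follow the key step.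
- Comparison: the chosen route forms ring C directly at the right size with O3 in place and needs only deprotection and acylation afterwards.

**Alternative 3:** Oxa-Diels–Alder of an ortho-quinone methide with a Z enol gallate.
- Disconnection: O1–C2 and C3–C4.
- Forward key step: a chiral BINOL-derived phosphoric acid dehydrates an ortho-hydroxybenzyl alcohol of ring A (O5 already galloylated) to the quinone methide, which adds the Z enol gallate of ring B. The cycloadduct is nona-O-benzyl epicatechin 3,5-di-O-gallate A3, the same compound as 23 (it carries nine benzyl groups).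
- For: this is by far the best step economy. Both esters are in place before ring formation, the adduct is one hydrogenolysis from the target, and the cis relationship follows from the Z geometry. On convergence and step count it is clearly superior to the chosen strategy.
- Against: both stereocentres and their absolute sense rest on one step with a weak dienophile. An enol ester is a poor nucleophile and offers the catalyst no hydrogen-bond donor, so rate and enantioselectivity are open. The electron-rich aryl group and the acyloxy group polarise the alkene in opposite senses, so the orientation is open too. The precursor has an aryl ester ortho to the benzylic alcohol, which invites acyl migration, and the quinone methide can self-condense.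
- Comparison: in the chosen route the configuration is secured by reliable chemistry before the uncertain step, and failure of that step cannot give a wrong stereoisomer. The price is a longer sequence.

Key step: step 8

Remark: allyl methoxymethyl ether is taken as purchasable, and the facial sense of step 1 is taken from the accepted chair model for diisopinocampheylboranes (reagent from (+)-α-pinene attacks the Si face of the aldehyde); should the sense prove opposite, the antipodal borane is used.

## Route

Step 1
Reactants: 1 3,4-bis(benzyloxy)benzaldehyde; 2 allyl methoxymethyl ether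
Product: 4 (1R,2R)-1-[3,4-bis(benzyloxy)phenyl]-2-(methoxymethoxy)but-3-en-1-ol, via allylborane 3 (not isolated)
Conditions: 2, s-BuLi, THF, −78 °C; (−)-Ipc2BOMe, −78 °C; BF3·OEt2; then 1, −78 °C → rt; NaOH, H2O2, 0 °C → rt
Reagents that add atoms: none
Why: Brown alkoxyallylboration: the (Z)-γ-alkoxyallylborane 3 reacts through a chair Zimmerman–Traxler transition state, so the Z geometry gives the syn 1,2-diol monoether, and the isopinocampheyl groups from (+)-α-pinene direct attack to the Si face of 1, setting C2 (R) and C3 (R) together. O3 is formed as its methoxymethyl ether and O1 as the free hydroxyl, so the two oxygens differ without a protecting-group step.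

Step 2
Reactants: 4 (1R,2R)-1-[3,4-bis(benzyloxy)phenyl]-2-(methoxymethoxy)but-3-en-1-ol; 5 trichloroethylene
Product: 6 1,2-bis(benzyloxy)-4-[(1R,2R)-1-{[(E)-1,2-dichloroethenyl]oxy}-2-(methoxymethoxy)but-3-en-1-yl]benzene
Conditions: KH, THF, 0 °C → rt; 5, −50 °C → rt
Reagents that add atoms: none
Why: The potassium alkoxide adds anti to dichloroacetylene released in situ from 5 and gives the (E)-1,2-dichlorovinyl ether, a masked ethynyl ether that is stable to base and chromatography. No bond to C2 is broken.

Step 3
Reactants: 6 1,2-bis(benzyloxy)-4-[(1R,2R)-1-{[(E)-1,2-dichloroethenyl]oxy}-2-(methoxymethoxy)but-3-en-1-yl]benzene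
Product: 8 (2R,3R)-3-[3,4-bis(benzyloxy)phenyl]-3-{[(E)-1,2-dichloroethenyl]oxy}-2-(methoxymethoxy)propan-1-ol, via aldehyde 7 (not isolated)
Conditions: OsO4 (cat.), NaIO4, 2,6-lutidine, dioxane/H2O, rt; then NaBH4, MeOH, 0 °C
Reagents that add atoms: osmium tetroxide, O=[Os](=O)(=O)=O, with sodium periodate, [Na+].[O-]I(=O)(=O)=O, as terminal oxidant (source of the new oxygen on C4)
Why: Lemieux–Johnson cleavage: OsO4 should dihydroxylate the monosubstituted alkene faster than the hindered, chlorine-deactivated enol ether or the arenes, and periodate cleaves the diol under lutidine buffering. Immediate borohydride reduction of 7 limits epimerisation at the α-alkoxy centre and β-elimination.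

Step 4
Reactants: 9 tert-butanol; 5 trichloroethylene
Product: 10 tert-butyl (E)-1,2-dichloroethenyl ether
Conditions: KH, THF, 0 °C; 5, −50 °C → rt; distillation
Reagents that add atoms: none
Why: The same anti addition of an alkoxide to dichloroacetylene formed in situ from 5; the product is a distillable liquid that stores the C4a≡C5 unit with O5 already attached.

Step 5
Reactants: 8 (2R,3R)-3-[3,4-bis(benzyloxy)phenyl]-3-{[(E)-1,2-dichloroethenyl]oxy}-2-(methoxymethoxy)propan-1-ol; 10 tert-butyl (E)-1,2-dichloroethenyl ether
Product: 13 1,2-bis(benzyloxy)-4-[(1R,2R)-5-tert-butoxy-1-{[(E)-1,2-dichloroethenyl]oxy}-2-(methoxymethoxy)pent-4-yn-1-yl]benzene, via triflate 11 (not isolated), via lithium tert-butoxyacetylide 12 (not isolated)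
Conditions: 8, Tf2O, 2,6-lutidine, CH2Cl2, −78 °C; separately 10, n-BuLi (2 equiv), THF, −78 → −40 °C; combine, THF/DMPU, −78 → −20 °C
Reagents that add atoms: none
Why: SN2 alkylation of a lithium alkoxyacetylide by a primary triflate forms C4–C4a; 12 arises from 10 by dehydrochlorination and chlorine–lithium exchange. The acetylide is too weak a base to attack the dichlorovinyl ether, and the triflate is used cold to forestall participation by the neighbouring acetal oxygen.

Step 6
Reactants: 13 1,2-bis(benzyloxy)-4-[(1R,2R)-5-tert-butoxy-1-{[(E)-1,2-dichloroethenyl]oxy}-2-(methoxymethoxy)pent-4-yn-1-yl]benzene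
Product: 15 1,2-bis(benzyloxy)-4-[(1R,2R)-5-tert-butoxy-1-(ethynyloxy)-2-(methoxymethoxy)pent-4-yn-1-yl]benzene, via lithium acetylide 14 (not isolated)
Conditions: n-BuLi (2.1 equiv), THF, −78 °C; MeOH, −78 °C; work-up and chromatography on deactivated silica at ≤ 0 °C, used at once
Reagents that add atoms: none
Why: Two equivalents of n-BuLi turn the dichlorovinyl ether into the lithium alkoxyacetylide 14 (loss of LiCl, then chlorine–lithium exchange), which is protonated cold; the internal tert-butyl ynol ether has no acidic hydrogen and is inert at −78 °C. The product is kept cold because a benzylic ethynyl ether can undergo a [3,3] shift or a retro-ene fragmentation on warming.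

Step 7
Reactants: 16 benzyl alcohol; 5 trichloroethylene
Product: 19 benzyl ethynyl ether, via benzyl dichlorovinyl ether 17 (not isolated), via lithium benzyloxyacetylide 18 (not isolated)
Conditions: KH, THF, 0 °C; 5, −50 °C → rt; then n-BuLi (2 equiv), −78 °C; MeOH, −78 °C; kept as a cold solution
Reagents that add atoms: none
Why: One-pot alkoxide addition to dichloroacetylene followed by double dehydrochlorination and protonation, the standard route to ethynyl ethers. The base is held to two equivalents at −78 °C to avoid benzylic lithiation, and the product is not warmed because benzyl alkynyl ethers rearrange sigmatropically.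

Step 8
Reactants: 15 1,2-bis(benzyloxy)-4-[(1R,2R)-5-tert-butoxy-1-(ethynyloxy)-2-(methoxymethoxy)pent-4-yn-1-yl]benzene; 19 benzyl ethynyl ether
Product: 20 7,3′,4′-tri-O-benzyl-5-O-tert-butyl-3-O-(methoxymethyl)epicatechin
Conditions: [Rh(cod)2]BF4 (5 mol%), rac-BINAP (5 mol%), CH2Cl2 (catalyst pre-hydrogenated to remove cod, then Ar); 15 and 19 (3 equiv) added slowly, 0 °C → rt
Reagents that add atoms: none
Why: Proposed new method: the cationic monovalent rhodium–BINAP fragment binds both alkynes of 15 and couples them oxidatively to a trivalent rhodacyclopentadiene, which forms C4a–C8a; 19 then inserts into a Rh–C bond and reductive elimination forms C5–C6 and C7–C8, releases the arene and returns monovalent rhodium. The closest known reaction type is the cationic rhodium/bisphosphine-catalysed [2+2+2] cycloaddition of tethered 1,6- and 1,7-diynes with monoalkynes, documented for heteroatom-substituted alkynes (ynamides, alkynyl ethers) but not for the union of three ynol ethers. Ring C closes in the oxidative coupling as a six-membered ring annulated to the metallacycle (four-atom tether C4–C3–C2–O1 between the alkynes), and ring A closes by insertion and reductive elimination, formally a [4+2] addition of 19 to the rhodacycle. No stereocentre is formed: C2 and C3 lie in the tether, no bond to them is made or broken, and the syn relationship of 4 becomes the 2,3-cis substitution of ring C. Two selectivities are needed. Cross-selectivity over homo-oligomerisation is served by the intramolecular first coupling and by slow addition of both alkynes to the catalyst. The orientation of 19 (CH to C5, C–OBn to C8, hence OBn on C7) is secured sterically by the tert-butoxy group on C5 against hydrogen on C8, and electronically because it joins each nucleophilic β-carbon of one ynol ether to the oxygen-bearing α-carbon of the next, the head-to-tail 1,3,5-pattern. The run stays at or below room temperature so that neither the tert-butyl ynol ether (loss of isobutene) nor the benzylic and benzyl ynol ethers (retro-ene, [3,3] shift) decay thermally.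

Step 9
Reactants: 20 7,3′,4′-tri-O-benzyl-5-O-tert-butyl-3-O-(methoxymethyl)epicatechin
Product: 21 7,3′,4′-tri-O-benzylepicatechin
Conditions: HCl (1.25 M in MeOH)/CH2Cl2, 1,3,5-trimethoxybenzene, 0 → 40 °C
Reagents that add atoms: none
Why: Acidolysis: the aryl tert-butyl ether ionises to the phenol, and the methoxymethyl acetal is exchanged into methanol as dimethoxymethane, while benzyl ethers are stable. Methanol and the sacrificial arene intercept the cations before they can alkylate ring A.

Step 10
Reactants: 21 7,3′,4′-tri-O-benzylepicatechin; 22 3,4,5-tris(benzyloxy)benzoic acid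
Product: 23 7,3′,4′-tri-O-benzylepicatechin 3,5-bis[3,4,5-tris(benzyloxy)benzoate]
Conditions: 22 (2.5 equiv), EDC·HCl, DMAP, CH2Cl2, rt
Reagents that add atoms: none
Why: Steglich-type carbodiimide esterification with DMAP acylates both the phenol O5 and the axial secondary alcohol O3. O7 and the ring B oxygens are blocked as benzyl ethers, so only the two intended esters can form.

Step 11
Reactants: 23 7,3′,4′-tri-O-benzylepicatechin 3,5-bis[3,4,5-tris(benzyloxy)benzoate]
Product: 24 epicatechin 3,5-di-O-gallate
Conditions: H2 (1 atm), Pd(OH)2/C, THF/MeOH, rt; filtration under Ar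
Reagents that add atoms: none
Why: Hydrogenolysis of the nine benzyl aryl ethers under neutral conditions, which should leave both esters and the cyclic benzylic C2–O1 bond intact. The stereocentres are not involved.

## Compound list

1 | 3,4-bis(benzyloxy)benzaldehyde | O=Cc1ccc(OCc2ccccc2)c(OCc2ccccc2)c1 | starting material
2 | allyl methoxymethyl ether, 3-(methoxymethoxy)prop-1-ene | C=CCOCOC | starting material
3 | [(Z)-3-(methoxymethoxy)allyl]diisopinocampheylborane (isopinocampheyl groups from (+)-α-pinene) | COCO/C=C\CB([C@@H]1C[C@@H]2C[C@H]([C@H]1C)C2(C)C)[C@@H]1C[C@@H]2C[C@H]([C@H]1C)C2(C)C | intermediate (not isolated)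
4 | (1R,2R)-1-[3,4-bis(benzyloxy)phenyl]-2-(methoxymethoxy)but-3-en-1-ol | C=C[C@@H](OCOC)[C@@H](c1ccc(OCc2ccccc2)c(OCc2ccccc2)c1)O | intermediate
5 | trichloroethylene | ClC=C(Cl)Cl | starting material
6 | 1,2-bis(benzyloxy)-4-[(1R,2R)-1-{[(E)-1,2-dichloroethenyl]oxy}-2-(methoxymethoxy)but-3-en-1-yl]benzene | C=C[C@@H](OCOC)[C@@H](c1ccc(OCc2ccccc2)c(OCc2ccccc2)c1)O/C(Cl)=C\Cl | intermediate
7 | (2S,3R)-3-[3,4-bis(benzyloxy)phenyl]-3-{[(E)-1,2-dichloroethenyl]oxy}-2-(methoxymethoxy)propanal | O=C[C@@H](OCOC)[C@@H](c1ccc(OCc2ccccc2)c(OCc2ccccc2)c1)O/C(Cl)=C\Cl | intermediate (not isolated)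
8 | (2R,3R)-3-[3,4-bis(benzyloxy)phenyl]-3-{[(E)-1,2-dichloroethenyl]oxy}-2-(methoxymethoxy)propan-1-ol | OC[C@@H](OCOC)[C@@H](c1ccc(OCc2ccccc2)c(OCc2ccccc2)c1)O/C(Cl)=C\Cl | intermediate
9 | tert-butanol | CC(C)(C)O | starting material
10 | tert-butyl (E)-1,2-dichloroethenyl ether | CC(C)(C)O/C(Cl)=C\Cl | intermediate
11 | (2R,3R)-3-[3,4-bis(benzyloxy)phenyl]-3-{[(E)-1,2-dichloroethenyl]oxy}-2-(methoxymethoxy)propyl trifluoromethanesulfonate | O=S(=O)(OC[C@@H](OCOC)[C@@H](c1ccc(OCc2ccccc2)c(OCc2ccccc2)c1)O/C(Cl)=C\Cl)C(F)(F)F | intermediate (not isolated)
12 | lithium tert-butoxyacetylide | [Li]C#COC(C)(C)C | intermediate (not isolated)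
13 | 1,2-bis(benzyloxy)-4-[(1R,2R)-5-tert-butoxy-1-{[(E)-1,2-dichloroethenyl]oxy}-2-(methoxymethoxy)pent-4-yn-1-yl]benzene | CC(C)(C)OC#CC[C@@H](OCOC)[C@@H](c1ccc(OCc2ccccc2)c(OCc2ccccc2)c1)O/C(Cl)=C\Cl | intermediate
14 | lithium acetylide of 15 (lithium on the terminal carbon of the O1 ethynyl ether) | CC(C)(C)OC#CC[C@@H](OCOC)[C@@H](c1ccc(OCc2ccccc2)c(OCc2ccccc2)c1)OC#C[Li] | intermediate (not isolated)
15 | 1,2-bis(benzyloxy)-4-[(1R,2R)-5-tert-butoxy-1-(ethynyloxy)-2-(methoxymethoxy)pent-4-yn-1-yl]benzene | CC(C)(C)OC#CC[C@@H](OCOC)[C@@H](c1ccc(OCc2ccccc2)c(OCc2ccccc2)c1)OC#C | intermediate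
16 | benzyl alcohol | OCc1ccccc1 | starting material
17 | benzyl (E)-1,2-dichloroethenyl ether | c1ccccc1CO/C(Cl)=C\Cl | intermediate (not isolated)
18 | lithium (benzyloxy)acetylide | [Li]C#COCc1ccccc1 | intermediate (not isolated)
19 | benzyl ethynyl ether | C#COCc1ccccc1 | intermediate
20 | 7,3′,4′-tri-O-benzyl-5-O-tert-butyl-3-O-(methoxymethyl)epicatechin, (2R,3R)-7-(benzyloxy)-2-[3,4-bis(benzyloxy)phenyl]-5-tert-butoxy-3-(methoxymethoxy)chromane | CC(C)(C)Oc1cc(OCc2ccccc2)cc2c1C[C@@H](OCOC)[C@@H](c1ccc(OCc3ccccc3)c(OCc3ccccc3)c1)O2 | intermediate
21 | 7,3′,4′-tri-O-benzylepicatechin, (2R,3R)-7-(benzyloxy)-2-[3,4-bis(benzyloxy)phenyl]chromane-3,5-diol | Oc1cc(OCc2ccccc2)cc2c1C[C@@H](O)[C@@H](c1ccc(OCc3ccccc3)c(OCc3ccccc3)c1)O2 | intermediate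
22 | 3,4,5-tris(benzyloxy)benzoic acid | O=C(O)c1cc(OCc2ccccc2)c(OCc2ccccc2)c(OCc2ccccc2)c1 | starting material
23 | 7,3′,4′-tri-O-benzylepicatechin 3,5-bis[3,4,5-tris(benzyloxy)benzoate] | O=C(Oc1cc(OCc2ccccc2)cc2c1C[C@@H](OC(=O)c1cc(OCc3ccccc3)c(OCc3ccccc3)c(OCc3ccccc3)c1)[C@@H](c1ccc(OCc3ccccc3)c(OCc3ccccc3)c1)O2)c1cc(OCc2ccccc2)c(OCc2ccccc2)c(OCc2ccccc2)c1 | intermediate
24 | epicatechin 3,5-di-O-gallate | O=C(Oc1cc(O)cc2c1C[C@@H](OC(=O)c1cc(O)c(O)c(O)c1)[C@@H](c1ccc(O)c(O)c1)O2)c1cc(O)c(O)c(O)c1 | target

## Step count and least certain steps

Total step count: 11. Longest linear sequence: 9 (steps 1, 2, 3, 5, 6, 8, 9, 10, 11).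

**Step 8 (key step, proposed new method).**
- What may go wrong: homo-oligomerisation of the electron-rich alkynes instead of the cross reaction; insertion of 19 in the reverse orientation, which would put the benzyloxy group on C6; Lewis-acid-induced loss of isobutene from the tert-butyl ynol ether; diversion of the terminal ynol ethers into rhodium vinylidene pathways.
- Fallback (metal-free, from known reaction types), from 15 back to 21:
  - Warming 15 in toluene triggers the retro-ene loss of isobutene typical of tert-butyl ynol ethers and gives the aldoketene (4R,5R)-5-[3,4-bis(benzyloxy)phenyl]-5-(ethynyloxy)-4-(methoxymethoxy)pent-1-en-1-one F1.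
  - Intramolecular ketene–alkoxyalkyne [2+2] cycloaddition onto the O1 ynol ether forms C4a–C8a and C5–C8 and gives the bicyclic 3-alkoxycyclobutenone (3R,4R)-3-[3,4-bis(benzyloxy)phenyl]-4-(methoxymethoxy)-2-oxabicyclo[4.2.0]oct-1(8)-en-7-one F2.
  - Danheiser benzannulation of F2 with 19 (4π opening to the vinylketene, [2+2] with 19, 4π opening, 6π closure, tautomerisation) builds ring A and gives 7,3′,4′-tri-O-benzyl-3-O-(methoxymethyl)epicatechin F3. Its 5-hydroxyl is free, and the benzyloxy group is fixed on C7 by the polarity of the ynol ether.
  - Removal of the methoxymethyl group from F3 with methanolic HCl returns to the route at 21.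
  - The weak point is that 19 and the O1 ynol ether of 15 are themselves heat-sensitive, so 19 would be added in portions.

**Step 3.**
- What may go wrong: competing oxidation of the dichlorovinyl enol ether by OsO4, or β-elimination of the dichlorovinyloxy group and epimerisation at the α-alkoxy centre of aldehyde 7 before it is reduced.
- Fallback (the alkene is cleaved before the dichlorovinyl group exists), from 4 back to 8:
  - Lemieux–Johnson cleavage of 4 gives (2S,3R)-3-[3,4-bis(benzyloxy)phenyl]-3-hydroxy-2-(methoxymethoxy)propanal F4.
  - Borohydride reduction gives (1R,2R)-1-[3,4-bis(benzyloxy)phenyl]-2-(methoxymethoxy)propane-1,3-diol F5.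
  - Selective tritylation of the primary hydroxyl (TrCl, pyridine) gives (1R,2R)-1-[3,4-bis(benzyloxy)phenyl]-2-(methoxymethoxy)-3-(triphenylmethoxy)propan-1-ol F6. Trityl is chosen because it cannot migrate to the neighbouring alkoxide.
  - KH and 5 give the dichlorovinyl ether 1,2-bis(benzyloxy)-4-[(1R,2R)-1-{[(E)-1,2-dichloroethenyl]oxy}-2-(methoxymethoxy)-3-(triphenylmethoxy)propyl]benzene F7.
  - Mild acid methanolysis of the trityl ether (catalytic TsOH, MeOH/CH2Cl2, 0 °C) returns to the route at 8.

**Step 9.**
- What may go wrong: capture of the tert-butyl or methoxymethyl cation by the nucleophilic C6 and C8 positions of ring A once O5 is a free phenol; acid-promoted heterolysis of the C2–O1 bond (epimerisation at C2) during the longer exposure that the alkyl acetal needs.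
- Fallback (the two ethers are removed in separate stages around the acylations), from 20 back to 23:
  - Brief treatment of 20 with dilute trifluoroacetic acid in CH2Cl2 at 0 °C with an arene scavenger cleaves only the aryl tert-butyl ether and gives 7,3′,4′-tri-O-benzyl-3-O-(methoxymethyl)epicatechin F3, the phenol also met in the fallback for step 8.
  - Esterification of O5 with 22 (EDC·HCl, DMAP) gives 7,3′,4′-tri-O-benzyl-3-O-(methoxymethyl)epicatechin 5-[3,4,5-tris(benzyloxy)benzoate] F8, whose acyloxy group makes ring A less nucleophilic.
  - Me2BBr at −78 °C removes the acetal without a free cation (the fragment leaves as bromomethyl methyl ether) and gives 7,3′,4′-tri-O-benzylepicatechin 5-[3,4,5-tris(benzyloxy)benzoate] F9.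
  - A second esterification with 22 at O3 returns to the route at 23.

## Further compounds

F1 | step 8 | (4R,5R)-5-[3,4-bis(benzyloxy)phenyl]-5-(ethynyloxy)-4-(methoxymethoxy)pent-1-en-1-one | O=C=CC[C@@H](OCOC)[C@@H](c1ccc(OCc2ccccc2)c(OCc2ccccc2)c1)OC#C
F2 | step 8 | (3R,4R)-3-[3,4-bis(benzyloxy)phenyl]-4-(methoxymethoxy)-2-oxabicyclo[4.2.0]oct-1(8)-en-7-one (C6 unassigned) | O=C1C=C2O[C@H](c3ccc(OCc4ccccc4)c(OCc4ccccc4)c3)[C@H](OCOC)CC12
F3 | step 8 | 7,3′,4′-tri-O-benzyl-3-O-(methoxymethyl)epicatechin | Oc1cc(OCc2ccccc2)cc2c1C[C@@H](OCOC)[C@@H](c1ccc(OCc3ccccc3)c(OCc3ccccc3)c1)O2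
F4 | step 3 | (2S,3R)-3-[3,4-bis(benzyloxy)phenyl]-3-hydroxy-2-(methoxymethoxy)propanal | O=C[C@@H](OCOC)[C@@H](c1ccc(OCc2ccccc2)c(OCc2ccccc2)c1)O
F5 | step 3 | (1R,2R)-1-[3,4-bis(benzyloxy)phenyl]-2-(methoxymethoxy)propane-1,3-diol | OC[C@@H](OCOC)[C@@H](c1ccc(OCc2ccccc2)c(OCc2ccccc2)c1)O
F6 | step 3 | (1R,2R)-1-[3,4-bis(benzyloxy)phenyl]-2-(methoxymethoxy)-3-(triphenylmethoxy)propan-1-ol | C(OC[C@@H](OCOC)[C@@H](c1ccc(OCc2ccccc2)c(OCc2ccccc2)c1)O)(c1ccccc1)(c1ccccc1)c1ccccc1
F7 | step 3 | 1,2-bis(benzyloxy)-4-[(1R,2R)-1-{[(E)-1,2-dichloroethenyl]oxy}-2-(methoxymethoxy)-3-(triphenylmethoxy)propyl]benzene | C(OC[C@@H](OCOC)[C@@H](c1ccc(OCc2ccccc2)c(OCc2ccccc2)c1)O/C(Cl)=C\Cl)(c1ccccc1)(c1ccccc1)c1ccccc1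
F8 | step 9 | 7,3′,4′-tri-O-benzyl-3-O-(methoxymethyl)epicatechin 5-[3,4,5-tris(benzyloxy)benzoate] | O=C(Oc1cc(OCc2ccccc2)cc2c1C[C@@H](OCOC)[C@@H](c1ccc(OCc3ccccc3)c(OCc3ccccc3)c1)O2)c1cc(OCc2ccccc2)c(OCc2ccccc2)c(OCc2ccccc2)c1
F9 | step 9 | 7,3′,4′-tri-O-benzylepicatechin 5-[3,4,5-tris(benzyloxy)benzoate] | O=C(Oc1cc(OCc2ccccc2)cc2c1C[C@@H](O)[C@@H](c1ccc(OCc3ccccc3)c(OCc3ccccc3)c1)O2)c1cc(OCc2ccccc2)c(OCc2ccccc2)c(OCc2ccccc2)c1
A1 | alternative 1 | racemic 7-(benzyloxy)-2-[3,4-bis(benzyloxy)phenyl]-3,5-bis(methoxymethoxy)-2H-chromene | COCOC1=Cc2c(OCOC)cc(OCc3ccccc3)cc2OC1c1ccc(OCc2ccccc2)c(OCc2ccccc2)c1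
A2 | alternative 2 | methyl cis-6-(benzyloxy)-2-[3,4-bis(benzyloxy)phenyl]-4-(triisopropylsilyloxy)-2,3-dihydrobenzofuran-3-carboxylate | COC(=O)[C@@H]1c2c(O[Si](C(C)C)(C(C)C)C(C)C)cc(OCc3ccccc3)cc2O[C@@H]1c1ccc(OCc2ccccc2)c(OCc2ccccc2)c1
A3 | alternative 3 | nona-O-benzyl epicatechin 3,5-di-O-gallate (identical with 23) | O=C(Oc1cc(OCc2ccccc2)cc2c1C[C@@H](OC(=O)c1cc(OCc3ccccc3)c(OCc3ccccc3)c(OCc3ccccc3)c1)[C@@H](c1ccc(OCc3ccccc3)c(OCc3ccccc3)c1)O2)c1cc(OCc2ccccc2)c(OCc2ccccc2)c(OCc2ccccc2)c1
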